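The quinone ring is disconnected at the C1–C6 bond. C1 (carbonyl), C2 (methoxy), C3–H and C4 (carbonyl) come from a 2‑methoxycyclobutenone; C5–H and the side‑chain‑bearing C6 are the two carbons of a homopropargylic alkyne. One thermolysis opens the four‑membered ring to an enynylketene, forms C1–C6 and closes the six‑membered quinone ring, giving the target directly with its (R)‑acetate already in place. The precursor is the 4‑alkynyl‑4‑hydroxy‑2‑methoxycyclobutenone 16, built from dimethyl squarate and an (R)‑epichlorohydrin‑derived alkyne. The methoxy position is fixed by silylating the tertiary alkoxide before a hydride reduction/acid carbonyl transposition, so that only the hydride‑derived carbinol can ionize.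

Key step: step 8

Remark on the chemistry: the ring carbinol carbon of 11–16 is formed without control and these compounds are carried as mixtures of two epimers; this is harmless because that carbon becomes the C4 carbonyl of the quinone. Compounds 12–16 should be handled at or below room temperature.

Step 1
Reactants: 1 1‑bromodecane; 2 (R)‑epichlorohydrin
Product: 4 (2R)‑1‑chlorotridecan‑2‑ol, via decylmagnesium bromide 3 (not isolated)
Conditions: Mg, THF, 40 °C; then CuI (10 mol %), 2, THF, −40 → 0 °C; 1 M HCl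
Reagents that add atoms: none
Why: Copper‑catalysed Grignard opening of the terminal epoxide (SN2 at the unsubstituted ring carbon) should outrun attack at the chloromethyl group at low temperature, and as no bond to the stereocenter is touched the (R) configuration of 2 is carried into 4.

Step 2
Reactants: 4 (2R)‑1‑chlorotridecan‑2‑ol; 5 lithium acetylide–ethylenediamine complex (LiC≡CH·H2NCH2CH2NH2)
Product: 7 (4R)‑pentadec‑1‑yn‑4‑ol, via (2R)‑2‑undecyloxirane 6 (not isolated)
Conditions: 5 (3 equiv), DMSO, 0 °C → rt; aq. NH4Cl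
Reagents that add atoms: none
Why: One equivalent of acetylide deprotonates the hydroxyl, the alkoxide closes to epoxide 6 by intramolecular Williamson displacement of the primary chloride, and a second equivalent opens 6 at its CH2 carbon (SN2 acetylide opening), so the C–O bond of the stereocenter is never broken and (R) is retained.

Step 3
Reactants: 7 (4R)‑pentadec‑1‑yn‑4‑ol
Product: 8 triethyl{[(4R)‑pentadec‑1‑yn‑4‑yl]oxy}silane
Conditions: Et3SiCl, imidazole, CH2Cl2, 0 °C → rt
Reagents that add atoms: chlorotriethylsilane, CC[Si](Cl)(CC)CC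
Why: Standard O‑silylation of a secondary alcohol gives an ether that tolerates n‑BuLi and hydride but is the most acid‑labile silyl group in the later intermediates.

Step 4
Reactants: 8 triethyl{[(4R)‑pentadec‑1‑yn‑4‑yl]oxy}silane; 9 dimethyl squarate
Product: 12 4‑{[tert‑butyl(dimethyl)silyl]oxy}‑2,3‑dimethoxy‑4‑{(4R)‑4‑[(triethylsilyl)oxy]pentadec‑1‑yn‑1‑yl}cyclobut‑2‑en‑1‑one, via lithium acetylide 10 (not isolated), via lithium alkoxide 11 (not isolated)
Conditions: n‑BuLi, THF, −78 °C; add to 9, THF, −78 °C; then t‑BuMe2SiOTf, −78 → 0 °C; aq. NaHCO3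
Reagents that add atoms: tert‑butyldimethylsilyl trifluoromethanesulfonate, CC(C)(C)[Si](C)(C)OS(=O)(=O)C(F)(F)F
Why: The alkynyllithium adds 1,2 to one of the two equivalent carbonyls of the squarate ester (standard organolithium addition to squarates, new carbinol center uncontrolled and inconsequential), and the silyl triflate caps the tertiary alkoxide in the same flask so that this oxygen can neither ionize nor be lost in step 5.

Step 5
Reactants: 12 the bis‑silylated dimethoxycyclobutenone
Product: 14 4‑{[tert‑butyl(dimethyl)silyl]oxy}‑4‑[(4R)‑4‑hydroxypentadec‑1‑yn‑1‑yl]‑2‑methoxycyclobut‑2‑en‑1‑one, via cyclobutenol 13 (not isolated)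
Conditions: i‑Bu2AlH, CH2Cl2, −78 °C; then 1 M HCl, THF, 0 °C → rt
Reagents that add atoms: water, O
Why: 1,2‑Reduction of the vinylogous ester carbonyl gives 13, whose only free hydroxyl ionizes in aqueous acid with help from the methoxy group at the far end of the allyl system, water adds and methanol is lost so that the carbonyl reappears next to the silyloxy carbon (Stork–Danheiser enone transposition), while the same acid cleaves the secondary triethylsilyl ether and spares the hindered tertiary tert‑butyldimethylsilyl ether.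

Step 6
Reactants: 14 the hydroxy silyloxy methoxycyclobutenone
Product: 15 (4R)‑1‑(1‑{[tert‑butyl(dimethyl)silyl]oxy}‑3‑methoxy‑4‑oxocyclobut‑2‑en‑1‑yl)pentadec‑1‑yn‑4‑yl acetate
Conditions: Ac2O, pyridine, DMAP (cat.), CH2Cl2, 0 °C
Reagents that add atoms: acetic anhydride, CC(=O)OC(C)=O
Why: Acyl transfer to the only free hydroxyl is unambiguous because the tertiary oxygen is still silylated, and esterification does not touch the C–O bond of the stereocenter.

Step 7
Reactants: 15 the silyl‑protected acetate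
Product: 16 4‑[(4R)‑4‑acetoxypentadec‑1‑yn‑1‑yl]‑4‑hydroxy‑2‑methoxycyclobut‑2‑en‑1‑one
Conditions: 48 % aq. HF, MeCN, 0 °C → rt
Reagents that add atoms: none
Why: Fluoride‑driven Si–O cleavage under mildly acidic conditions frees the tertiary hydroxyl without generating the base‑sensitive cyclobutenone alkoxide and leaves the acetate and the enol ether intact.

Step 8
Reactants: 16 4‑[(4R)‑4‑acetoxypentadec‑1‑yn‑1‑yl]‑4‑hydroxy‑2‑methoxycyclobut‑2‑en‑1‑one
Product: 19 2‑[(2R)‑2‑acetoxytridecyl]‑6‑methoxy‑1,4‑benzoquinone, via enynylketene 17 (not isolated), via ring diradical 18 (not isolated)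
Conditions: toluene (degassed, ca. 0.01 M), 110 °C, Ar
Reagents that add atoms: none
Why: Heating should trigger conrotatory four‑electron electrocyclic opening of the C1–C4 bond of the cyclobutenone, the hydroxyl turning outward so that the alkynyl arm lies cis to the new ketene carbon in 17. The ketene carbon then bonds to the distal alkyne carbon (the C1–C6 bond of the quinone), a six‑membered closure, endo at the alkyne, that gives the aromatic ring diradical 18; transfer of the hydroxyl hydrogen to the adjacent ring carbon radical (C5) delivers the quinone. The closest known reaction is the Moore rearrangement of 4‑alkynyl‑4‑hydroxycyclobutenones to 1,4‑benzoquinones, driven by release of four‑ring strain. No stereocenter is formed, the remote (R)‑acetate center is a spectator, and both carbinol epimers of 16 converge because that carbon becomes the C4 carbonyl. The selectivity required is six‑ over five‑membered closure, which the plain CH2 substituent on the distal alkyne carbon should secure because it gives no stabilization to the exocyclic vinyl radical of the five‑ring pathway. The positions of methoxy (C2) and hydrogen (C3, C5) are fixed by the substrate, in which methoxy sits alpha to the carbonyl and the alkyne carbon next to the carbinol ends as C5–H.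

Compound list
1 | 1‑bromodecane | CCCCCCCCCCBr | starting material
2 | (R)‑epichlorohydrin | ClC[C@H]1CO1 | starting material
3 | decylmagnesium bromide (C10H21MgBr) | CCCCCCCCCC[Mg]Br | intermediate
4 | (2R)‑1‑chlorotridecan‑2‑ol | CCCCCCCCCCC[C@H](CCl)O | intermediate
5 | lithium acetylide–ethylenediamine complex | [Li+].[C-]#C.NCCN | starting material
6 | (2R)‑2‑undecyloxirane | CCCCCCCCCCC[C@@H]1CO1 | intermediate
7 | (4R)‑pentadec‑1‑yn‑4‑ol | CCCCCCCCCCC[C@H](CC#C)O | intermediate
8 | triethyl{[(4R)‑pentadec‑1‑yn‑4‑yl]oxy}silane | CCCCCCCCCCC[C@H](CC#C)O[Si](CC)(CC)CC | intermediate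
9 | dimethyl squarate (3,4‑dimethoxycyclobut‑3‑ene‑1,2‑dione) | COC1=C(OC)C(=O)C1=O | starting material
10 | {(4R)‑4‑[(triethylsilyl)oxy]pentadec‑1‑yn‑1‑yl}lithium | CCCCCCCCCCC[C@H](CC#C[Li])O[Si](CC)(CC)CC | intermediate
11 | lithium 2,3‑dimethoxy‑4‑oxo‑1‑{(4R)‑4‑[(triethylsilyl)oxy]pentadec‑1‑yn‑1‑yl}cyclobut‑2‑en‑1‑olate (both epimers) | CCCCCCCCCCC[C@H](CC#CC1(O[Li])C(OC)=C(OC)C1=O)O[Si](CC)(CC)CC | intermediate
12 | 4‑{[tert‑butyl(dimethyl)silyl]oxy}‑2,3‑dimethoxy‑4‑{(4R)‑4‑[(triethylsilyl)oxy]pentadec‑1‑yn‑1‑yl}cyclobut‑2‑en‑1‑one (both epimers) | CCCCCCCCCCC[C@H](CC#CC1(O[Si](C)(C)C(C)(C)C)C(OC)=C(OC)C1=O)O[Si](CC)(CC)CC | intermediate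
13 | 4‑{[tert‑butyl(dimethyl)silyl]oxy}‑2,3‑dimethoxy‑4‑{(4R)‑4‑[(triethylsilyl)oxy]pentadec‑1‑yn‑1‑yl}cyclobut‑2‑en‑1‑ol (stereoisomer mixture at the ring) | CCCCCCCCCCC[C@H](CC#CC1(O[Si](C)(C)C(C)(C)C)C(OC)=C(OC)C1O)O[Si](CC)(CC)CC | intermediate
14 | 4‑{[tert‑butyl(dimethyl)silyl]oxy}‑4‑[(4R)‑4‑hydroxypentadec‑1‑yn‑1‑yl]‑2‑methoxycyclobut‑2‑en‑1‑one (both epimers) | CCCCCCCCCCC[C@H](CC#CC1(O[Si](C)(C)C(C)(C)C)C=C(OC)C1=O)O | intermediate
15 | (4R)‑1‑(1‑{[tert‑butyl(dimethyl)silyl]oxy}‑3‑methoxy‑4‑oxocyclobut‑2‑en‑1‑yl)pentadec‑1‑yn‑4‑yl acetate (both epimers) | CCCCCCCCCCC[C@H](CC#CC1(O[Si](C)(C)C(C)(C)C)C=C(OC)C1=O)OC(C)=O | intermediate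
16 | 4‑[(4R)‑4‑acetoxypentadec‑1‑yn‑1‑yl]‑4‑hydroxy‑2‑methoxycyclobut‑2‑en‑1‑one (both epimers) | CCCCCCCCCCC[C@H](CC#CC1(O)C=C(OC)C1=O)OC(C)=O | intermediate
17 | enynylketene O=C=C(OMe)–CH=C(OH)–C≡C–CH2–CH(OAc)–C11H23, alkynyl arm cis to the ketene‑bearing carbon, (R) at the acetate carbon | CCCCCCCCCCC[C@H](CC#C/C(O)=C\C(OC)=C=O)OC(C)=O | intermediate
18 | 2‑[(2R)‑2‑acetoxytridecyl]‑4‑hydroxy‑6‑methoxyphenoxyl carrying an aryl radical at C3 (ring diradical) | CCCCCCCCCCC[C@H](Cc1[c]c(O)cc(OC)c1[O])OC(C)=O | intermediate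
19 | 2‑[(2R)‑2‑acetoxytridecyl]‑6‑methoxy‑1,4‑benzoquinone | CCCCCCCCCCC[C@H](CC1=CC(=O)C=C(OC)C1=O)OC(C)=O | target

Total step count: 8. Longest linear sequence: 8 steps (1 and 2 to 19); 5 enters at step 2 and 9 at step 4.

Steps most likely to fail

Step 8. The ketene may close onto the near alkyne carbon (five‑membered closure), or the ring diradical may be quenched by hydrogen abstraction from the side chain or solvent instead of from the hydroxyl. Thermal loss of acetic acid is a further possibility. The fallback sets out from 4 and returns at 19, building the quinone by phenol oxidation instead. Chlorohydrin 4 is closed with NaOH in MeOH/H2O and epoxide 6 is isolated. Guaiacol is converted with MOMCl/i‑Pr2NEt into 1‑methoxy‑2‑(methoxymethoxy)benzene F1, which is lithiated ortho to the acetal oxygen (n‑BuLi, THF, 0 °C). With BF3·OEt2 at −78 °C the aryllithium opens 6 at its CH2 carbon to give (2R)‑1‑[3‑methoxy‑2‑(methoxymethoxy)phenyl]tridecan‑2‑ol F2, with the stereocenter untouched. Acetylation (Ac2O, pyridine) gives (2R)‑1‑[3‑methoxy‑2‑(methoxymethoxy)phenyl]tridecan‑2‑yl acetate F3. CF3CO2H in wet CH2Cl2 at 0 °C removes the acetal to give (2R)‑1‑(2‑hydroxy‑3‑methoxyphenyl)tridecan‑2‑yl acetate F4. Teuber oxidation of the free para position with (KSO3)2NO and KH2PO4 in aqueous acetone should then give 19.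

Step 5. The acid‑triggered events may not stay in order. If cleavage of the secondary silyl ether is slow, longer acid exposure is needed, and under it the tertiary silyl ether can be lost, the wrong carbinol can ionize, or a second methanol can be expelled. The fallback sets out from 12 and returns at 14, replacing Brønsted‑acid hydrolysis by acylative activation and separating the deprotection. Luche reduction of 12 (NaBH4, CeCl3·7H2O, MeOH, −40 °C) gives 13, which is isolated. Its only free hydroxyl is converted into the trifluoroacetate with (CF3CO)2O/pyridine in CH2Cl2 at −78 °C; ionization and aqueous NaHCO3 work‑up should give 4‑{[tert‑butyl(dimethyl)silyl]oxy}‑2‑methoxy‑4‑{(4R)‑4‑[(triethylsilyl)oxy]pentadec‑1‑yn‑1‑yl}cyclobut‑2‑en‑1‑one F5. Pyridinium p‑toluenesulfonate in MeOH at 0 °C then removes only the triethylsilyl ether to give 14.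

Step 7. Si–O cleavage at the hindered tertiary center may be sluggish, and forcing it invites acid‑promoted loss of methanol from the ring or hydrolysis of the acetate. The fallback sets out from 8 (with 9) and returns at 16, avoiding any late tertiary desilylation. Alkoxide 11 is trapped with Me3SiCl instead, giving 2,3‑dimethoxy‑4‑{(4R)‑4‑[(triethylsilyl)oxy]pentadec‑1‑yn‑1‑yl}‑4‑[(trimethylsilyl)oxy]cyclobut‑2‑en‑1‑one F6. Reduction with i‑Bu2AlH and treatment with 1 M HCl/THF effects the transposition and then strips both silyl groups to give 4‑hydroxy‑4‑[(4R)‑4‑hydroxypentadec‑1‑yn‑1‑yl]‑2‑methoxycyclobut‑2‑en‑1‑one F7. Ac2O/pyridine at 0 °C without acyl‑transfer catalyst should acetylate only the secondary hydroxyl and give 16.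

Further compounds
F1 | step 8 | 1‑methoxy‑2‑(methoxymethoxy)benzene | COCOc1ccccc1OC
F2 | step 8 | (2R)‑1‑[3‑methoxy‑2‑(methoxymethoxy)phenyl]tridecan‑2‑ol | CCCCCCCCCCC[C@H](Cc1cccc(OC)c1OCOC)O
F3 | step 8 | (2R)‑1‑[3‑methoxy‑2‑(methoxymethoxy)phenyl]tridecan‑2‑yl acetate | CCCCCCCCCCC[C@H](Cc1cccc(OC)c1OCOC)OC(C)=O
F4 | step 8 | (2R)‑1‑(2‑hydroxy‑3‑methoxyphenyl)tridecan‑2‑yl acetate | CCCCCCCCCCC[C@H](Cc1cccc(OC)c1O)OC(C)=O
F5 | step 5 | 4‑{[tert‑butyl(dimethyl)silyl]oxy}‑2‑methoxy‑4‑{(4R)‑4‑[(triethylsilyl)oxy]pentadec‑1‑yn‑1‑yl}cyclobut‑2‑en‑1‑one | CCCCCCCCCCC[C@H](CC#CC1(O[Si](C)(C)C(C)(C)C)C=C(OC)C1=O)O[Si](CC)(CC)CC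
F6 | step 7 | 2,3‑dimethoxy‑4‑{(4R)‑4‑[(triethylsilyl)oxy]pentadec‑1‑yn‑1‑yl}‑4‑[(trimethylsilyl)oxy]cyclobut‑2‑en‑1‑one | CCCCCCCCCCC[C@H](CC#CC1(O[Si](C)(C)C)C(OC)=C(OC)C1=O)O[Si](CC)(CC)CC
F7 | step 7 | 4‑hydroxy‑4‑[(4R)‑4‑hydroxypentadec‑1‑yn‑1‑yl]‑2‑methoxycyclobut‑2‑en‑1‑one | CCCCCCCCCCC[C@H](CC#CC1(O)C=C(OC)C1=O)O
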